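Remark: ring A is numbered C1 (methyl), C2-H, C3-H, C4 (aryl), C5 (bearing the exocyclic carbon C7) and C6 (arylethynyl). The name and connectivity of the key-step precursor 8 and product 10 agree with each other and with the target, so both are used unchanged. All four oxygens are carried as methyl ethers, so the two rings on C7 stay identical until the last step.

## Structural features

Selaginellin U (17) is built on a tetrasubstituted benzene, ring A, which carries a methyl group on C1, a 4-hydroxyphenyl ring on C4, the exocyclic carbon C7 on C5 and a 4-hydroxyphenylethynyl group on C6. C7 bears one 4-hydroxyphenyl ring and is doubly bonded to a cyclohexa-2,5-dienone, so the C7 unit is a p-quinone methide. The dienone ring is symmetric and proton tautomerism exchanges the roles of the two rings on C7, so there is no alkene isomerism and the molecule has no stereocentre. The fragile groups are the electrophilic quinone methide, the three free phenols and the diaryl alkyne, which sits ortho to a carbon that easily becomes a stabilised trityl-type cation. The real difficulty is the contiguous C4–C5–C6 array: C7 is fully substituted and lies between the C4 aryl ring and the C6 alkyne, so every bond to C7 is made in a crowded pocket. Four different substituents must also be placed on neighbouring ring carbons without ambiguity. The key step uses the fact that C7 is a single carbon at the ketone oxidation level between C5 and an aryl group: it can enter as carbon monoxide by migratory insertion into a C5–palladium bond, which moves the bond-forming metal one atom out of the pocket.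

## Logic of the disconnections

**17 to 15.** No skeletal bond is cut first. The C7=C bond of the quinone methide and the four O–H bonds of 17 are traced back, by way of 16, to the C7–OH bond and the four O–CH3 bonds of 15. This removes the only electrophilic group and all acidic protons, and makes the two rings on C7 identical. The forward step must cleave four aryl methyl ethers without touching the alkyne and without letting the C7 cation close onto the C4 ring.

**15 to 12.** The C7–aryl bond is cut, giving ketone 12 and the aryl nucleophile 14, which comes from 13. Either of the identical rings can be taken off, and the cut turns a quaternary carbinol into a diaryl ketone. The forward step is a 1,2-addition to a carbonyl flanked by two ortho substituents; the nucleophile must be small and reactive and the ketone cannot enolise.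

**12 to 10.** The C6–C(sp) bond is cut, giving bromide 10 and alkyne 11. The alkyne is placed late so that it is absent during the carbonylation. The forward step is an oxidative addition at a bromide with two ortho neighbours, helped by the adjacent ketone.

**10 to 8.** The C5–C7 and C7–aryl bonds are cut together, giving iodide 8, carbon monoxide 9 and boronic acid 5. Three simple components replace a hindered ketone, and C7 becomes a one-carbon gas. The forward step must choose iodide over bromide and carbonylative over direct coupling.

**8 to 6.** The C5–I bond is traced back to a C5–N bond through diazonium salt 7. The amino group of 6 is what directed the earlier halogenation, and it is removed exactly where the iodide is needed. The forward step is the diazotisation of a weakly basic aniline with two ortho substituents.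

**6 to 4.** The C4–aryl bond is cut, giving dibromide 4 and a second use of 5. This leaves a simple trisubstituted aniline. The forward coupling must pick the bromide with one ortho neighbour over the bromide wedged between the amino and methyl groups.

**4 to 1.** The two C–Br bonds are cut, and a temporary C–S bond para to nitrogen is added, leading through 3 and 2 to 1. The sulfonic acid blocks the para position so that halogenation can only go ortho, and it leaves again as sulfuric acid. The forward steps are a thermodynamic para-sulfonation, a bromination with exactly two equivalents and a clean protodesulfonation.

## Other disconnections considered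

**Alternative 1:** The cut goes through C3–C4 and C5–C6 of ring A after the ring is taken back to a cyclohexene. In the forward sense the diene (E)-tert-butyl(dimethyl)[(2-methylbuta-1,3-dien-1-yl)oxy]silane A2 would add to the enone (E)-1,3-bis(4-methoxyphenyl)prop-2-en-1-one A3 in a Diels–Alder reaction. The product would be the racemic adduct {2-[tert-butyl(dimethyl)silyloxy]-6-(4-methoxyphenyl)-3-methylcyclohex-3-en-1-yl}(4-methoxyphenyl)methanone A1, with the aroyl group cis to the silyloxy group and trans to the aryl group.
- In its favour: one pericyclic step would place methyl, aryl, aroyl and the C6 oxygen on four neighbouring carbons. The regiochemistry follows from the 1-oxygen of the diene, and no metal, no CO and no halogen discrimination is needed. On positional control it is better than the chosen plan, whose step 3 must tell two bromides apart.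
- Against it here: three stereocentres are made only to be destroyed, and the enone is a sluggish dienophile. Ring A must be raised by two oxidation levels while the C6 oxygen is kept, yet A1 is a β-silyloxy ketone that should lose silanol by E1cB elimination far more easily, and that loss removes the handle for the alkyne. After aromatisation the oxygen would still have to become a sulfonate and be coupled.
- Comparison: both plans arrive at a ketone of the type of 12 and share steps 7 and 8, so the endgame is equal. The cycloaddition is mechanistically simpler than a three-component palladium cycle, but the aromatisation is not. About nine to ten operations against eight makes it slightly worse in step count.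

**Alternative 2:** The cut removes three bonds of ring A: C5–C6, C1–C2 and C3–C4. In the forward sense the diyne but-2-yn-1-yl 1,1,3-tris(4-methoxyphenyl)prop-2-yn-1-yl ether A5 would be cyclotrimerised with acetylene A6 on a monovalent rhodium catalyst such as RhCl(PPh3)3. The product would be 1,1,7-tris(4-methoxyphenyl)-4-methyl-1,3-dihydroisobenzofuran A4.
- In its favour: C7 would already be quaternary, with both aryl groups, before ring A exists, so no nucleophile has to reach a shielded carbonyl. On this point it is better than the chosen plan, which still needs step 7. Three C–C bonds and two rings would form at once, the gem-diaryl tether favours cyclisation, and there is no halogen regiochemistry.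
- Against it here: the tether remains as a cyclic ether whose CH2–O carbon must become the first alkyne carbon. That means opening an acid-labile trityl ether that recloses readily, oxidation to the aldehyde, a one-carbon homologation to the terminal alkyne and a Sonogashira coupling, all next to a carbon that ionises easily. Both alkynes of A5 are internal and one is next to a quaternary centre, so the crossed cyclotrimerisation may be slow beside self-reaction.
- Comparison: handling A6 is no easier than handling CO, so the two are equal there. About two operations to A5, one key step and five to six afterwards make it equal to or slightly longer than the chosen plan, with a less certain endgame.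

**Alternative 3:** The cut goes through C1–C2 and C4–C5. In the forward sense the bis(silyl enol ether) 1-methoxy-1,3-bis(trimethylsilyloxy)penta-1,3-diene A8 would react with the 3-oxo acetal 3,3-dimethoxy-1-(4-methoxyphenyl)propan-1-one A9 under TiCl4. The terminal carbon of A8 would attack the activated acetal carbon, the central carbon would close on the ketone, and loss of methanol and water would give methyl 2-hydroxy-6-(4-methoxyphenyl)-3-methylbenzoate A7.
- In its favour: ring A would appear already aromatic, with no stereocentre and no oxidation step. Methyl, C6 oxygen, C7 ester and C4 aryl would be fixed by the different electrophilicity of acetal and ketone; this regiocontrol is better than that of step 3, and no pressurised gas or palladium is needed for the ring-forming step. Because both aryl groups on C7 are the same, the ester could take them in one double addition, which equals the chosen plan in operations. The route is more convergent, with a shorter longest linear sequence, and is better on that count.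
- Against it here: C7 arrives as an ester carbonyl between the C4 aryl ring and the C6 substituent. Both C7–aryl bonds must then be made by attack on a shielded carbonyl, which is the event that CO insertion in step 5 avoids for the first of them. Benzoates with two ortho substituents add organometallics slowly, and the second addition passes through 12 in any case. The hydrogen-bonded phenol must also be converted into a sulfonate before alkynylation.
- Comparison: about two operations each to A8 and A9, then cyclocondensation, sulfonylation, alkynylation, double aryl addition and demethylation give nine operations with a longest linear sequence of about six, against eight linear steps. The ring construction is stronger; the construction of C7 is weaker.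

Key step: step 5

## Route

Step 1
Reactants: 1 3-methylaniline
Product: 2 4-amino-2-methylbenzenesulfonic acid
Conditions: H2SO4 (1.0 equiv), o-dichlorobenzene, 180 °C, removal of H2O
Reagents that add atoms: sulfuric acid, OS(=O)(=O)O
Why: Baking sulfonation (electrophilic aromatic sulfonation under thermodynamic control): the anilinium hydrogensulfate loses water to the N-sulfamate, which rearranges on heating to the ring sulfonic acid para to nitrogen, as in the manufacture of sulfanilic acid. The para position of 1 is thereby blocked, so only the two positions ortho to nitrogen remain for the next step.

Step 2
Reactants: 2 4-amino-2-methylbenzenesulfonic acid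
Product: 4 2,6-dibromo-3-methylaniline, via 4-amino-3,5-dibromo-2-methylbenzenesulfonic acid 3 (not isolated)
Conditions: Br2 (2.0 equiv), H2O, 0–10 °C; then H2SO4 (to ca. 65%), 150–160 °C, steam distillation
Reagents that add atoms: bromine, BrBr
Why: Electrophilic bromination takes the only two activated positions left, the carbons ortho to nitrogen; exactly two equivalents of bromine at low temperature should avoid ipso-bromodesulfonation. Heating 3 in aqueous H2SO4 reverses the sulfonation (protodesulfonation by ipso protonation, driven by steam removal of the volatile aniline), the classical route to 2,6-dibromoanilines.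

Step 3
Reactants: 4 2,6-dibromo-3-methylaniline; 5 4-methoxyphenylboronic acid (1.0 equiv)
Product: 6 3-bromo-4'-methoxy-4-methylbiphenyl-2-amine
Conditions: Pd(PPh3)4 (3 mol%), Na2CO3, toluene/EtOH/H2O, 80 °C
Reagents that add atoms: none
Why: Site-selective Suzuki–Miyaura coupling: zerovalent palladium should add faster to the C–Br bond with NH2 on one side and H on the other than to the one wedged between NH2 and CH3, and one equivalent of 5 limits double arylation. Once the aryl group is in place the remaining bromide has two ortho substituents and is slower still.

Step 4
Reactants: 6 3-bromo-4'-methoxy-4-methylbiphenyl-2-amine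
Product: 8 3-bromo-2-iodo-4'-methoxy-4-methylbiphenyl, via arenediazonium tosylate 7 (not isolated)
Conditions: TsOH·H2O (3 equiv), NaNO2 (2 equiv), KI (2.5 equiv), MeCN/H2O, 10 °C → rt
Reagents that add atoms: potassium iodide, [K+].[I-]
Why: Diazotisation and iodo-dediazoniation (Sandmeyer-type, without copper because iodide itself reduces the diazonium ion to the aryl radical). The tosylate conditions in acetonitrile suit weakly basic, hindered anilines, and the anisyl positions nearest the diazonium group are meta to methoxy, so intramolecular azo coupling is not expected.

Step 5
Reactants: 8 3-bromo-2-iodo-4'-methoxy-4-methylbiphenyl; 9 carbon monoxide; 5 4-methoxyphenylboronic acid (1.5 equiv)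
Product: 10 [2-bromo-6-(4-methoxyphenyl)-3-methylphenyl](4-methoxyphenyl)methanone
Conditions: PdCl2(IPr)(3-chloropyridine) (3 mol%; IPr = 1,3-bis(2,6-diisopropylphenyl)imidazol-2-ylidene), Cs2CO3 (3 equiv), CO (4 bar), chlorobenzene, 80 °C
Reagents that add atoms: none
Why: Carbonylative Suzuki–Miyaura coupling: the carbene-ligated zerovalent palladium formed from the precatalyst inserts into the weak C5–I bond of 8, CO binds and migrates into the aryl–palladium bond, and the resulting aroylpalladium iodide holds the metal one atom outside the pocket made by the C4 aryl ring and the C6 bromine. The carbonate-activated boronate of 5 then transfers its aryl group to this divalent palladium, and reductive elimination forms the C7–aryl bond and frees the catalyst. The closest known reaction type is the carbonylative coupling of 2,6-disubstituted aryl iodides with arylboronic acids under bulky N-heterocyclic carbene–palladium catalysis. No ring is closed and no stereocentre is formed. Iodide-over-bromide selectivity rests on the bond strengths and on the low electron density of CO-saturated palladium at 80 °C, which should not add to the hindered C6–Br bond. Carbonylative-over-direct selectivity rests on the two ortho groups, which slow transmetalation at the arylpalladium stage while CO insertion relieves strain, and on the CO pressure. A carbonate base and a moderate temperature disfavour C–H acylation of the C4 aryl ring by the aroylpalladium, and 5 is kept near 1.5 equiv so that the product bromide is left alone.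

Step 6
Reactants: 10 [2-bromo-6-(4-methoxyphenyl)-3-methylphenyl](4-methoxyphenyl)methanone; 11 4-ethynylanisole
Product: 12 (4-methoxyphenyl){6-(4-methoxyphenyl)-2-[(4-methoxyphenyl)ethynyl]-3-methylphenyl}methanone
Conditions: PdCl2(MeCN)2 (3 mol%), XPhos (9 mol%), Cs2CO3 (2.5 equiv), MeCN, 80 °C
Reagents that add atoms: none
Why: Copper-free Sonogashira coupling: the C6–Br bond is activated by the ortho aroyl group, and the bulky, electron-rich XPhos–palladium catalyst suits bromides with two ortho substituents. Leaving out copper avoids oxidative alkyne dimerisation and metal-promoted cyclisation of the new ortho-alkynyl ketone.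

Step 7
Reactants: 12 (4-methoxyphenyl){6-(4-methoxyphenyl)-2-[(4-methoxyphenyl)ethynyl]-3-methylphenyl}methanone; 13 4-bromoanisole
Product: 15 bis(4-methoxyphenyl){6-(4-methoxyphenyl)-2-[(4-methoxyphenyl)ethynyl]-3-methylphenyl}methanol, via 4-methoxyphenyllithium 14 (not isolated)
Conditions: 13 (3 equiv), n-BuLi (2.9 equiv), THF, −78 °C; then 12, −78 → 0 °C; H2O quench at 0 °C
Reagents that add atoms: none
Why: Bromine–lithium exchange gives 14, which adds 1,2 to the non-enolisable diaryl ketone; the rod-shaped alkyne on C6 leaves one flank of the carbonyl open to the small aryllithium. Both aryl groups on C7 are now identical, so no stereocentre arises, and a cold quench keeps the lithium alkoxide from adding to the neighbouring alkyne.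

Step 8
Reactants: 15 bis(4-methoxyphenyl){6-(4-methoxyphenyl)-2-[(4-methoxyphenyl)ethynyl]-3-methylphenyl}methanol
Product: 17 Selaginellin U, via tetraphenol carbinol 16 (not isolated)
Conditions: BBr3 (8 equiv), CH2Cl2, −78 → 0 °C; then H2O, rt
Reagents that add atoms: none
Why: Lewis-acid ether cleavage: BBr3 coordinates each methoxy oxygen and bromide removes the methyl group by SN2, while the carbinol ionises to a C7 cation that is strongly stabilised by its para-oxygenated rings. Hydrolysis gives 16, which should lose water spontaneously to the conjugated quinone methide; the cation is a poor electrophile and would have to attack the C4 ring meta to its oxygen, so closure to a fluorene is not expected to compete.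

## Compound list

1 | 3-methylaniline | Cc1cccc(N)c1 | starting material
2 | 4-amino-2-methylbenzenesulfonic acid | Cc1cc(N)ccc1S(=O)(=O)O | intermediate
3 | 4-amino-3,5-dibromo-2-methylbenzenesulfonic acid | Cc1c(Br)c(N)c(Br)cc1S(=O)(=O)O | intermediate (not isolated)
4 | 2,6-dibromo-3-methylaniline | Cc1ccc(Br)c(N)c1Br | intermediate
5 | 4-methoxyphenylboronic acid | COc1ccc(B(O)O)cc1 | starting material
6 | 3-bromo-4'-methoxy-4-methylbiphenyl-2-amine | Cc1ccc(-c2ccc(OC)cc2)c(N)c1Br | intermediate
7 | 3-bromo-4'-methoxy-4-methylbiphenyl-2-diazonium 4-methylbenzenesulfonate | Cc1ccc(-c2ccc(OC)cc2)c([N+]#N)c1Br.Cc1ccc(S(=O)(=O)[O-])cc1 | intermediate (not isolated)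
8 | 3-bromo-2-iodo-4'-methoxy-4-methylbiphenyl | Cc1ccc(-c2ccc(OC)cc2)c(I)c1Br | intermediate
9 | carbon monoxide | [C-]#[O+] | starting material
10 | [2-bromo-6-(4-methoxyphenyl)-3-methylphenyl](4-methoxyphenyl)methanone | Cc1ccc(-c2ccc(OC)cc2)c(C(=O)c2ccc(OC)cc2)c1Br | intermediate
11 | 4-ethynylanisole | COc1ccc(C#C)cc1 | starting material
12 | (4-methoxyphenyl){6-(4-methoxyphenyl)-2-[(4-methoxyphenyl)ethynyl]-3-methylphenyl}methanone | Cc1ccc(-c2ccc(OC)cc2)c(C(=O)c2ccc(OC)cc2)c1C#Cc1ccc(OC)cc1 | intermediate
13 | 4-bromoanisole | COc1ccc(Br)cc1 | starting material
14 | 4-methoxyphenyllithium | [Li]c1ccc(OC)cc1 | intermediate (not isolated)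
15 | bis(4-methoxyphenyl){6-(4-methoxyphenyl)-2-[(4-methoxyphenyl)ethynyl]-3-methylphenyl}methanol | Cc1ccc(-c2ccc(OC)cc2)c(C(O)(c2ccc(OC)cc2)c2ccc(OC)cc2)c1C#Cc1ccc(OC)cc1 | intermediate
16 | bis(4-hydroxyphenyl){6-(4-hydroxyphenyl)-2-[(4-hydroxyphenyl)ethynyl]-3-methylphenyl}methanol | Cc1ccc(-c2ccc(O)cc2)c(C(O)(c2ccc(O)cc2)c2ccc(O)cc2)c1C#Cc1ccc(O)cc1 | intermediate (not isolated)
17 | Selaginellin U, 4-[(4-hydroxyphenyl){6-(4-hydroxyphenyl)-2-[(4-hydroxyphenyl)ethynyl]-3-methylphenyl}methylidene]cyclohexa-2,5-dien-1-one | Cc1ccc(-c2ccc(O)cc2)c(C(=C2C=CC(=O)C=C2)c2ccc(O)cc2)c1C#Cc1ccc(O)cc1 | target

## Step count and least certain steps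

Total step count: 8. Longest linear sequence: 8 steps, from 1 to 17; 5, 9, 11 and 13 are commercial partners.

**Step 5 (key step).**
- Risks: direct coupling without CO if transmetalation at the arylpalladium outruns insertion; C–H acylation of the C4 aryl ring by the aroylpalladium, which would close a five-membered ketone ring; and oxidative addition at the C6–Br bond once the activating ketone is present.
- Fallback: this sets out from 8 and comes back at 10. Iodine–magnesium exchange with i-PrMgCl·LiCl in THF at −40 °C, which leaves the bromide alone, and addition of the arylmagnesium to 4-methoxybenzaldehyde should give racemic [2-bromo-6-(4-methoxyphenyl)-3-methylphenyl](4-methoxyphenyl)methanol F1. Oxidation of this benzylic alcohol with MnO2 in CH2Cl2 should give 10. The aldehyde is an unshielded electrophile, so the hindered nucleophile can reach it.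

**Step 3.**
- Risk: insufficient discrimination between the two C–Br bonds, together with double arylation, because the steric difference is one methyl group.
- Fallback: this sets out from 2 and comes back at 6, replacing steps 2 and 3. Each halogen is introduced separately while the sulfonic acid still blocks the para position.
  - Iodination of 2 with ICl (1 equiv) in aqueous acetic acid should go to the less hindered ortho position and give 4-amino-5-iodo-2-methylbenzenesulfonic acid F2.
  - Suzuki–Miyaura coupling of F2 with 5 in water (Pd(OAc)2, Na2CO3, 60 °C) should give 4-amino-5-(4-methoxyphenyl)-2-methylbenzenesulfonic acid F3.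
  - Bromination with Br2 (1 equiv) in water at the only remaining position ortho to nitrogen should give 4-amino-3-bromo-5-(4-methoxyphenyl)-2-methylbenzenesulfonic acid F4.
  - Protodesulfonation in hot aqueous H2SO4 should then deliver 6 with the regiochemistry fixed by construction.

**Step 6.**
- Risks: slow oxidative addition at a bromide with two ortho neighbours, and base-induced side reactions of the alkyne or of the ortho-alkynyl ketone during a long reaction.
- Fallback: this sets out from 10 and comes back at 12. The alkyne is delivered as a preformed tin acetylide in a base-free Stille coupling. Deprotonation of 11 with n-BuLi and quenching with Bu3SnCl should give tributyl[(4-methoxyphenyl)ethynyl]stannane F5, which would be coupled with 10 using Pd(PPh3)4 in toluene at 100 °C. Alkynyl groups transfer from tin faster than any other group, and no base is present.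

**Step 7.**
- Risks: failure of the 1,2-addition because both faces of the carbonyl are screened by the ortho groups of ring A, with electron-transfer reduction taking over, or addition of the alkoxide to the neighbouring alkyne on warming.
- Fallback: this sets out from 8 and comes back at 15. It reverses the polarity at C7 and gives up CO as the source of C7. Iodine–magnesium exchange on 8 with i-PrMgCl·LiCl at −40 °C and addition of the arylmagnesium to the unhindered 4,4'-dimethoxybenzophenone should give [2-bromo-6-(4-methoxyphenyl)-3-methylphenyl]bis(4-methoxyphenyl)methanol F6. Copper-free Sonogashira coupling of F6 with 11 (PdCl2(MeCN)2, XPhos, Cs2CO3) would then give 15. The cost is a more hindered bromide in that coupling.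

**Step 8.**
- Risks: incomplete cleavage of the four ethers; Friedel–Crafts closure of the C7 cation onto the C4 aryl ring under the Lewis acid; and addition of boron–bromine or hydrogen–bromine across the alkyne.
- Fallback: this sets out from 15 and comes back at 17. Nucleophilic demethylation replaces the Lewis acid, so no cation is formed while the ethers are cleaved. Sodium ethanethiolate (NaSEt) in DMF at 120 °C should remove the four methyl groups by SN2 and give, after neutralisation, the tetraphenol carbinol 16, here isolated. Stirring 16 in acetic acid at room temperature should dehydrate it to 17. No compound outside the compound list is made (entry F0).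

## Further compounds

F1 | step 5 | [2-bromo-6-(4-methoxyphenyl)-3-methylphenyl](4-methoxyphenyl)methanol (racemic) | Cc1ccc(-c2ccc(OC)cc2)c(C(O)c2ccc(OC)cc2)c1Br
F2 | step 3 | 4-amino-5-iodo-2-methylbenzenesulfonic acid | Cc1cc(N)c(I)cc1S(=O)(=O)O
F3 | step 3 | 4-amino-5-(4-methoxyphenyl)-2-methylbenzenesulfonic acid | Cc1cc(N)c(-c2ccc(OC)cc2)cc1S(=O)(=O)O
F4 | step 3 | 4-amino-3-bromo-5-(4-methoxyphenyl)-2-methylbenzenesulfonic acid | Cc1c(Br)c(N)c(-c2ccc(OC)cc2)cc1S(=O)(=O)O
F5 | step 6 | tributyl[(4-methoxyphenyl)ethynyl]stannane | CCCC[Sn](CCCC)(CCCC)C#Cc1ccc(OC)cc1
F6 | step 7 | [2-bromo-6-(4-methoxyphenyl)-3-methylphenyl]bis(4-methoxyphenyl)methanol | Cc1ccc(-c2ccc(OC)cc2)c(C(O)(c2ccc(OC)cc2)c2ccc(OC)cc2)c1Br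
F0 | step 8 | none | none
A1 | alternative 1 | racemic {2-[tert-butyl(dimethyl)silyloxy]-6-(4-methoxyphenyl)-3-methylcyclohex-3-en-1-yl}(4-methoxyphenyl)methanone, aroyl cis to silyloxy and trans to aryl (relative configuration) | CC1=CC[C@H](c2ccc(OC)cc2)[C@@H](C(=O)c2ccc(OC)cc2)[C@H]1O[Si](C)(C)C(C)(C)C
A2 | alternative 1 | (E)-tert-butyl(dimethyl)[(2-methylbuta-1,3-dien-1-yl)oxy]silane | C=C/C(C)=C/O[Si](C)(C)C(C)(C)C
A3 | alternative 1 | (E)-1,3-bis(4-methoxyphenyl)prop-2-en-1-one | COc1ccc(/C=C/C(=O)c2ccc(OC)cc2)cc1
A4 | alternative 2 | 1,1,7-tris(4-methoxyphenyl)-4-methyl-1,3-dihydroisobenzofuran | Cc1ccc(-c2ccc(OC)cc2)c2c1COC2(c1ccc(OC)cc1)c1ccc(OC)cc1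
A5 | alternative 2 | but-2-yn-1-yl 1,1,3-tris(4-methoxyphenyl)prop-2-yn-1-yl ether | CC#CCOC(C#Cc1ccc(OC)cc1)(c1ccc(OC)cc1)c1ccc(OC)cc1
A6 | alternative 2 | acetylene | C#C
A7 | alternative 3 | methyl 2-hydroxy-6-(4-methoxyphenyl)-3-methylbenzoate | COC(=O)c1c(O)c(C)ccc1-c1ccc(OC)cc1
A8 | alternative 3 | 1-methoxy-1,3-bis(trimethylsilyloxy)penta-1,3-diene (alkene geometry unassigned) | CC=C(O[Si](C)(C)C)C=C(OC)O[Si](C)(C)C
A9 | alternative 3 | 3,3-dimethoxy-1-(4-methoxyphenyl)propan-1-one | COc1ccc(C(=O)CC(OC)OC)cc1
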